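**Plan**

- Retrosynthesis: the two aryl silyl ethers (5-O, 3'-O) are removed last. The C2–C3 bond of ring C is cut to an aryl benzyl ether carrying a terminal diazoketone. The O1–CH2 ether bond is cut to a ring A acetophenone and a ring B benzyl alcohol. The C2'–geranyl bond is cut to 2-bromoisovanillin and geranyl bromide.
- Forward: ring B is geranylated at C2' through its arylcopper and joined to ring A by Mitsunobu etherification (O1–C2). The methyl ketone is converted to the diazoketone. Ring C, the only ring that is made, is closed last by carbene C–H insertion, followed by desilylation.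
- Enabling feature: C2 is at once α to O1 and benzylic to ring B, whose C4'-methoxy group is para to C1'. In the open ether this hydridic C–H lies 1,6 to C3 across the ortho acyl/ether pair on C4a/C8a of ring A.
- Stereochemistry: C2 (S) is set in the ring closure by a chiral dirhodium carboxylate (catalyst control). The E double bond comes from geranyl bromide and is never touched.

Key step: step 10

Remark: the antipode of Rh2(PTTL)4 that favours (2S) in step 10 is the one used.
Remark: compounds 1, 4 and 11 are taken as commercial. "Geranyl" means (2E)-3,7-dimethylocta-2,6-dien-1-yl.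

**Step 1**
Reactants: 1 2-bromo-3-hydroxy-4-methoxybenzaldehyde
Product: 2 2-(2-bromo-3-hydroxy-4-methoxyphenyl)-1,3-dioxolane
Conditions: ethylene glycol, p-TsOH (cat.), toluene, reflux, Dean–Stark
Reagents that add atoms: ethylene glycol, OCCO
Why: Acid-catalysed acetalisation driven by azeotropic removal of water masks the aldehyde against the organolithium of step 3.

**Step 2**
Reactants: 2 2-(2-bromo-3-hydroxy-4-methoxyphenyl)-1,3-dioxolane
Product: 3 2-[2-bromo-4-methoxy-3-(methoxymethoxy)phenyl]-1,3-dioxolane
Conditions: NaH, MOMCl, DMF, 0 °C to rt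
Reagents that add atoms: chloromethyl methyl ether (MOMCl), COCCl
Why: Williamson-type O-alkylation of the phenoxide gives a MOM ether that tolerates and chelates an ortho aryllithium, where a silyl ether could migrate from O to C.

**Step 3**
Reactants: 3 2-[2-bromo-4-methoxy-3-(methoxymethoxy)phenyl]-1,3-dioxolane; 4 geranyl bromide
Product: 7 2-[2-geranyl-4-methoxy-3-(methoxymethoxy)phenyl]-1,3-dioxolane, via aryllithium 5 (not isolated), via arylcopper 6 (not isolated)
Conditions: n-BuLi, THF, −78 °C; CuBr·SMe2, −78 to −40 °C; then 4, −40 to 0 °C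
Reagents that add atoms: none
Why: Bromine–lithium exchange gives an aryllithium chelated by the MOM and dioxolane oxygens, transmetalation gives the arylcopper of monovalent copper, and SN2 allylic substitution at the primary carbon of 4 should keep the E geometry (no stereocentre is formed).

**Step 4**
Reactants: 7 2-[2-geranyl-4-methoxy-3-(methoxymethoxy)phenyl]-1,3-dioxolane
Product: 8 2-geranyl-3-hydroxy-4-methoxybenzaldehyde
Conditions: 3 M aq. HCl/THF (1:2), rt to 40 °C
Reagents that add atoms: water, O
Why: Acetal hydrolysis removes dioxolane and MOM in one operation, and the formyl-deactivated phenol in dilute aqueous acid at or below 40 °C should not cyclise onto the geranyl double bond.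

**Step 5**
Reactants: 8 2-geranyl-3-hydroxy-4-methoxybenzaldehyde
Product: 9 3-[tert-butyl(dimethyl)silyl]oxy-2-geranyl-4-methoxybenzaldehyde
Conditions: TBSCl, imidazole, DMF, rt
Reagents that add atoms: tert-butyldimethylsilyl chloride (TBSCl), CC(C)(C)[Si](C)(C)Cl
Why: Standard imidazole-promoted silylation of a phenol installs a group that is inert to carbenes and can be removed by fluoride at the end.

**Step 6**
Reactants: 9 3-[tert-butyl(dimethyl)silyl]oxy-2-geranyl-4-methoxybenzaldehyde
Product: 10 {3-[tert-butyl(dimethyl)silyl]oxy-2-geranyl-4-methoxyphenyl}methanol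
Conditions: NaBH4, MeOH, 0 °C
Reagents that add atoms: none
Why: Chemoselective 1,2-hydride reduction of the aldehyde leaves the isolated alkenes and the aryl silyl ether untouched.

**Step 7**
Reactants: 11 1-(2,6-dihydroxy-4-methoxyphenyl)ethanone
Product: 12 1-[2-hydroxy-4-methoxy-6-(triisopropylsilyloxy)phenyl]ethanone
Conditions: TIPSCl (1.05 equiv), imidazole, CH2Cl2, 0 °C to rt
Reagents that add atoms: triisopropylsilyl chloride (TIPSCl), CC(C)[Si](Cl)(C(C)C)C(C)C
Why: Monosilylation of the symmetrical diol should stop after one group because the remaining hydroxyl is locked in a hydrogen bond to the acetyl carbonyl and the TIPS group is bulky.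

**Step 8**
Reactants: 10 {3-[tert-butyl(dimethyl)silyl]oxy-2-geranyl-4-methoxyphenyl}methanol; 12 1-[2-hydroxy-4-methoxy-6-(triisopropylsilyloxy)phenyl]ethanone
Product: 13 1-[2-({3-[tert-butyl(dimethyl)silyl]oxy-2-geranyl-4-methoxyphenyl}methoxy)-4-methoxy-6-(triisopropylsilyloxy)phenyl]ethanone
Conditions: PPh3, DIAD, THF, 0 °C to rt
Reagents that add atoms: none
Why: Mitsunobu etherification displaces the alkoxyphosphonium ion of the primary benzylic alcohol with the acidic ortho-acyl phenol under neutral conditions that keep both silyl ethers in place.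

**Step 9**
Reactants: 13 1-[2-({3-[tert-butyl(dimethyl)silyl]oxy-2-geranyl-4-methoxyphenyl}methoxy)-4-methoxy-6-(triisopropylsilyloxy)phenyl]ethanone
Product: 15 2-diazo-1-[2-({3-[tert-butyl(dimethyl)silyl]oxy-2-geranyl-4-methoxyphenyl}methoxy)-4-methoxy-6-(triisopropylsilyloxy)phenyl]ethanone, via trifluoroacetyl diketone 14 (not isolated)
Conditions: LiN(SiMe3)2, THF, −78 °C; CF3CO2CH2CF3; cold 5% aq. HCl work-up; then MsN3, Et3N, H2O, MeCN, rt
Reagents that add atoms: methanesulfonyl azide (MsN3), CS(=O)(=O)N=[N+]=[N-]; 2,2,2-trifluoroethyl trifluoroacetate, FC(F)(F)COC(=O)C(F)(F)F (its CF3CO group is carried only by intermediate 14)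
Why: Detrifluoroacetylative diazo transfer (a Regitz-type transfer to the activated trifluoroacetyl ketone): the kinetic lithium enolate of the methyl ketone is trifluoroacetylated, and the 1,3-diketone takes up N2 from MsN3 while losing the trifluoroacetyl group as the N-acylsulfonamide; the bulky TIPS group and −78 °C should prevent silyl transfer to the enolate.

**Step 10**
Reactants: 15 2-diazo-1-[2-({3-[tert-butyl(dimethyl)silyl]oxy-2-geranyl-4-methoxyphenyl}methoxy)-4-methoxy-6-(triisopropylsilyloxy)phenyl]ethanone
Product: 16 (2S)-2-{3-[tert-butyl(dimethyl)silyl]oxy-2-geranyl-4-methoxyphenyl}-7-methoxy-5-(triisopropylsilyloxy)chroman-4-one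
Conditions: Rh2(PTTL)4 (1 mol %, antipode that gives (2S)-16; PTTL = N-phthaloyl-tert-leucinate, a carboxylate of divalent rhodium), CH2Cl2, −20 to 0 °C, slow addition of 15 to 0.01 M
Reagents that add atoms: none
Why: Rh2(PTTL)4 expels N2 from 15 to give an electrophilic rhodium carbene at the future C3, which inserts into the pro-S C–H bond of the ArO–CH2–Ar' group (future C2) through a three-centre, hydride-transfer-like transition state with retention at carbon, forming C2–C3 and releasing the catalyst. The closest known reaction type is the intramolecular C–H insertion of 2-alkoxyaryl diazoketones next to the ether oxygen under chiral dirhodium carboxylate catalysis to give chroman-4-ones, together with the insertion of aryldiazoacetates into aryl benzyl ethers that gives 2-aryl-2,3-dihydrobenzofurans. Ring C (O1–C2–C3–C4–C4a–C8a) closes as a 1,6-insertion through a six-membered chair-like transition state in which both reacting carbons are ring members, the ortho acyl/ether pair on ring A holding them within reach. C2 is the only new stereocentre and is under catalyst control: the chiral pocket of the four N-phthaloyl-tert-leucinate ligands differentiates the two enantiotopic benzylic hydrogens, and the neutral conditions cannot open the product by retro-oxa-Michael reaction. The step needs insertion to win over oxonium ylide formation with [1,2]-benzyl shift at the same oxygen, over addition to the geranyl alkenes and over attack on the silyl ether oxygens; the C–H bond is doubly activated (α to O1, benzylic to the para-methoxy ring B), the trisubstituted alkenes can only be reached through rings of ten or more members, the peri OTIPS oxygen is shielded and carries no α-C–H, and slow addition at high dilution suppresses bimolecular pathways.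

**Step 11**
Reactants: 16 (2S)-2-{3-[tert-butyl(dimethyl)silyl]oxy-2-geranyl-4-methoxyphenyl}-7-methoxy-5-(triisopropylsilyloxy)chroman-4-one
Product: 17 (2S)-2-(2-geranyl-3-hydroxy-4-methoxyphenyl)-5-hydroxy-7-methoxychroman-4-one
Conditions: Bu4NF (2.5 equiv), AcOH (2.5 equiv), THF, 0 °C
Reagents that add atoms: none
Why: Fluoride cleaves both aryl silyl ethers through Si–F bond formation in an acetic-acid-buffered medium that should avoid base-induced ring opening (racemisation at C2) and acid-induced cyclisation of the 3'-hydroxyl onto the geranyl chain.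

**Compound list**

1 | 2-bromo-3-hydroxy-4-methoxybenzaldehyde | COc1ccc(C=O)c(Br)c1O | starting material
2 | 2-(2-bromo-3-hydroxy-4-methoxyphenyl)-1,3-dioxolane | COc1ccc(C2OCCO2)c(Br)c1O | intermediate
3 | 2-[2-bromo-4-methoxy-3-(methoxymethoxy)phenyl]-1,3-dioxolane | COCOc1c(OC)ccc(C2OCCO2)c1Br | intermediate
4 | geranyl bromide, (2E)-1-bromo-3,7-dimethylocta-2,6-diene | BrC/C=C(\C)CCC=C(C)C | starting material
5 | aryllithium from 3 (lithium at C2 of the ring; not isolated) | COCOc1c(OC)ccc(C2OCCO2)c1[Li] | intermediate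
6 | arylcopper from 5 (copper at C2 of the ring; not isolated) | COCOc1c(OC)ccc(C2OCCO2)c1[Cu] | intermediate
7 | 2-[2-geranyl-4-methoxy-3-(methoxymethoxy)phenyl]-1,3-dioxolane | COCOc1c(OC)ccc(C2OCCO2)c1C/C=C(\C)CCC=C(C)C | intermediate
8 | 2-geranyl-3-hydroxy-4-methoxybenzaldehyde | COc1ccc(C=O)c(C/C=C(\C)CCC=C(C)C)c1O | intermediate
9 | 3-[tert-butyl(dimethyl)silyl]oxy-2-geranyl-4-methoxybenzaldehyde | COc1ccc(C=O)c(C/C=C(\C)CCC=C(C)C)c1O[Si](C)(C)C(C)(C)C | intermediate
10 | {3-[tert-butyl(dimethyl)silyl]oxy-2-geranyl-4-methoxyphenyl}methanol | COc1ccc(CO)c(C/C=C(\C)CCC=C(C)C)c1O[Si](C)(C)C(C)(C)C | intermediate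
11 | 1-(2,6-dihydroxy-4-methoxyphenyl)ethanone | CC(=O)c1c(O)cc(OC)cc1O | starting material
12 | 1-[2-hydroxy-4-methoxy-6-(triisopropylsilyloxy)phenyl]ethanone | CC(=O)c1c(O)cc(OC)cc1O[Si](C(C)C)(C(C)C)C(C)C | intermediate
13 | 1-[2-({3-[tert-butyl(dimethyl)silyl]oxy-2-geranyl-4-methoxyphenyl}methoxy)-4-methoxy-6-(triisopropylsilyloxy)phenyl]ethanone | CC(=O)c1c(OCc2ccc(OC)c(O[Si](C)(C)C(C)(C)C)c2C/C=C(\C)CCC=C(C)C)cc(OC)cc1O[Si](C(C)C)(C(C)C)C(C)C | intermediate
14 | 4,4,4-trifluoro-1-[aryl of 13]butane-1,3-dione (not isolated) | O=C(CC(=O)C(F)(F)F)c1c(OCc2ccc(OC)c(O[Si](C)(C)C(C)(C)C)c2C/C=C(\C)CCC=C(C)C)cc(OC)cc1O[Si](C(C)C)(C(C)C)C(C)C | intermediate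
15 | 2-diazo-1-[aryl of 13]ethanone | [N-]=[N+]=CC(=O)c1c(OCc2ccc(OC)c(O[Si](C)(C)C(C)(C)C)c2C/C=C(\C)CCC=C(C)C)cc(OC)cc1O[Si](C(C)C)(C(C)C)C(C)C | intermediate
16 | (2S)-2-{3-[tert-butyl(dimethyl)silyl]oxy-2-geranyl-4-methoxyphenyl}-7-methoxy-5-(triisopropylsilyloxy)chroman-4-one | COc1cc(O[Si](C(C)C)(C(C)C)C(C)C)c2c(c1)O[C@H](c1ccc(OC)c(O[Si](C)(C)C(C)(C)C)c1C/C=C(\C)CCC=C(C)C)CC2=O | intermediate
17 | (2S)-2-(2-geranyl-3-hydroxy-4-methoxyphenyl)-5-hydroxy-7-methoxychroman-4-one | COc1cc(O)c2c(c1)O[C@H](c1ccc(OC)c(O)c1C/C=C(\C)CCC=C(C)C)CC2=O | target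

**Count**

Total steps: 11. Longest linear sequence: 10 (steps 1–6, then 8–11); step 7 is a one-step branch.

**Steps most likely to fail, with fallbacks**

Step 10. The carbene may be diverted into oxonium ylide formation at the benzylic ether oxygen with [1,2]-benzyl shift, or into addition to the geranyl double bonds. The catalyst may also discriminate the two benzylic hydrogens poorly.
The fallback forms O1–C2 instead of C2–C3 and sets out from 9 and 12. The dianion of 12 (LiN(SiMe3)2, 2.2 equiv, THF, −78 °C) is added to aldehyde 9 to give the racemic β-hydroxy ketone F1. Intramolecular Mitsunobu etherification (PPh3, DIAD, THF) closes ring C to the racemic bis-silyl flavanone F2. Kinetic resolution by asymmetric transfer hydrogenation (RuCl(p-cymene)[(R,R)-TsDPEN] or its mirror image, whichever consumes the (2R)-ketone faster, HCO2H/Et3N) should reduce the (2R)-enantiomer to the cis-flavan-4-ol F3. The unreacted (2S)-ketone is compound 16, where the route is rejoined before step 11.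

Step 3. The doubly flanked aryl metal may be protonated before it couples, and the allylic substitution may leak to SN2' attack or lose the E geometry.
The fallback sets out from 3. Miyaura borylation (Pd(OAc)2, SPhos, B2pin2, KOAc, dioxane, 90 °C) gives the aryl pinacol boronate F4. Cross-coupling with 4 through a π-allyl complex formed by zerovalent palladium (Pd(PPh3)4, aq. K3PO4, THF, 60 °C) should join the aryl group to the unhindered allyl terminus and return to the route at 7.

Step 8. Etherification of the hindered, hydrogen-bonded phenol may be slow, and the electron-rich benzylic oxyphosphonium ion may ionise and alkylate ring A at carbon.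
The fallback sets out from 10. MsCl, Et3N in CH2Cl2 should give the benzylic chloride F5 through in situ displacement of the mesylate. Williamson etherification of the unprotected diol 11 (K2CO3, Bu4NI cat., dry acetone, 40 °C) should give the mono-ether F6, the second hydroxyl staying hydrogen-bonded. Silylation (TIPSOTf, 2,6-lutidine, CH2Cl2, 0 °C) returns to the route at 13.

**Further compounds**

F1 | step 10 | racemic 3-{3-[tert-butyl(dimethyl)silyl]oxy-2-geranyl-4-methoxyphenyl}-3-hydroxy-1-[2-hydroxy-4-methoxy-6-(triisopropylsilyloxy)phenyl]propan-1-one | O=C(CC(O)c1ccc(OC)c(O[Si](C)(C)C(C)(C)C)c1C/C=C(\C)CCC=C(C)C)c1c(O)cc(OC)cc1O[Si](C(C)C)(C(C)C)C(C)C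
F2 | step 10 | racemic 2-{3-[tert-butyl(dimethyl)silyl]oxy-2-geranyl-4-methoxyphenyl}-7-methoxy-5-(triisopropylsilyloxy)chroman-4-one | COc1cc(O[Si](C(C)C)(C(C)C)C(C)C)c2c(c1)OC(c1ccc(OC)c(O[Si](C)(C)C(C)(C)C)c1C/C=C(\C)CCC=C(C)C)CC2=O
F3 | step 10 | (2R,4R)-2-{3-[tert-butyl(dimethyl)silyl]oxy-2-geranyl-4-methoxyphenyl}-7-methoxy-5-(triisopropylsilyloxy)chroman-4-ol (cis) | COc1cc(O[Si](C(C)C)(C(C)C)C(C)C)c2c(c1)O[C@@H](c1ccc(OC)c(O[Si](C)(C)C(C)(C)C)c1C/C=C(\C)CCC=C(C)C)C[C@H]2O
F4 | step 3 | 2-[4-methoxy-3-(methoxymethoxy)-2-(4,4,5,5-tetramethyl-1,3,2-dioxaborolan-2-yl)phenyl]-1,3-dioxolane | COCOc1c(OC)ccc(C2OCCO2)c1B1OC(C)(C)C(C)(C)O1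
F5 | step 8 | tert-butyl{[3-(chloromethyl)-2-geranyl-6-methoxyphenyl]oxy}dimethylsilane | COc1ccc(CCl)c(C/C=C(\C)CCC=C(C)C)c1O[Si](C)(C)C(C)(C)C
F6 | step 8 | 1-[2-({3-[tert-butyl(dimethyl)silyl]oxy-2-geranyl-4-methoxyphenyl}methoxy)-6-hydroxy-4-methoxyphenyl]ethanone | CC(=O)c1c(O)cc(OC)cc1OCc1ccc(OC)c(O[Si](C)(C)C(C)(C)C)c1C/C=C(\C)CCC=C(C)C
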